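One percent of the X charged is 0.520 mM here, so G can be counted in the same unit as E and X. X turns into E with Q as catalyst under held Z, and Sunday's flask is the one asked about, at 40 min.

| setting | Sunday's | Friday's | flask |
|---|---|---|---|
| X | 0.052 M | 0.052 M | 0.052 M |
| Z | 23 mM (held) | 23 mM (held) | 23 mM (held) |
| G | 2.6 mM | 1.7 mM | 2.60 mM |
| Q | 1.3 mM | 1.3 mM | 1.3 mM |
| remark | the very flask that is asked about, followed so far | run made earlier |  |
| time |  |  | 40 min |

| run | time / min | E / % | X / % |
|---|---|---|---|
| Sunday's | 0.500 | 1.2 | 95.8 |
| Sunday's | 1.50 | 5.8 | 90.3 |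
| Sunday's | 3.00 | 13.8 | 81.7 |
| Sunday's | 4.00 | 19.9 | 75.3 |
| Sunday's | 6.00 | 31.3 | 63.3 |
| Sunday's | 8.00 | 42.8 | 52.8 |
| Friday's | 3.00 | 14.2 | 82.6 |
| Friday's | 5.00 | 26.1 | 71.3 |
| Friday's | 8.00 | 42.8 | 54.9 |
| Friday's | 15.0 | 70.7 | 25.8 |
| Friday's | 25.0 | 89.6 | 5.7 |
| Friday's | 40.0 | 96.5 | 0.5 |

(readings scatter by 0.5 percentage points)

* the E standing at 40 min, as a percentage of the X charged
* the change that raises the amount of E at 40 min, in percent of the X charged most ("none" if none brings more than 2 percentage points) (north-east / south-west / south / none)
* amount of E at 40 min, in percent of the X charged, after north-east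

- north-east: doubling the transfer coefficient of Z, all else as stated
- south-west: doubling the saturation concentration of Z, all else as stated
- south: doubling the amount of Q, all else as stated

- what was read earlier has a scatter of 0.5 percentage points, one standard deviation
- at the start none of Z is in solution

At 8.00 min Sunday's flask reads 42.8 % of E and Friday's 42.8 %, yet Sunday's X stands at 52.8 % and Friday's at 54.9 %. Equal E with less X reads as 2.1 percentage points of X gone elsewhere in Sunday's flask beyond what went elsewhere in Friday's.

Write the balance of G, charged in the smaller amount, as the limiting reagent of a side path. If each G takes one X, Sunday loses 5.00 % of its X and Friday 3.27 %. That difference of 1.7 points fits the gap, given a scatter of 0.5 points per reading. So on that count Sunday's flask keeps 95.0 % of its X for E, and that share is the ceiling.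

Friday still held 0.5 % of X at 40.0 min. Taking that for Sunday, I reckon 94.5 % of E. The three changes leave [G] as charged, so I expect them to win about that X, less than the 2 points required.

The forecast, holding that “G appears to take up X roughly one-for-one”, gives 94.5 %, best change none, and 94.8 % after north-east.

The simulation gives 94.5 %, best change none, and 94.9 % after north-east, whose gain is 0.49 points.

    2 D → L (k = 0.259 M⁻¹ s⁻¹)
    X + G → J (k = 0.448 M⁻¹ s⁻¹)
    X + D + Q → Q + E (k = 223 M⁻² s⁻¹)
    Z ⇌ D, rate k4*(csat - [D]) (kL = 0.00353 s⁻¹)

Sunday's ceiling less the 0.55 % of X left at 40.0 min is 94.5 %, and at 400 min this flask stands at 95.0 %. The neighbour charged with 0.0065 M of G, 0.125 equiv to X, has a ceiling of 87.5 %. Less its 0.45 % of X left, that is 87.0 %, and at 40.0 min the neighbour gives 87.0 %, with J at 12.5 % of the X charged and G at 0 % of its own charge.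

(Readings and results were generated by integration for substances that don't exist.)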